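The ten-membered carbocycle is disconnected to a cyclohexene: ring carbons C3, C4 (with its methyl), C5, C6, C1 and C2 are the six ring carbons of (S)-carvone, whose cis ring alkene becomes the Z C4=C5 bond. One anionic oxy-Cope rearrangement cleaves C1–C6 and joins C8 to C9, which inserts C7–C10, enlarges the six-membered ring to the ten-membered ring, creates the E C1=C10 alkene and the C6 enolate, and relays the carvone stereocentre to C8. Its precursor is a trans-1,2-divinylcyclohexenol: isopropenyl on C1, hydroxyl and an (E)-2-(4-methoxybenzyloxy)vinyl group on C6, a silyl ether on C3.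

Key step: step 7

Remark on numbering: locants C1 to C15 are those of the target skeleton (C1 furanone ketone, C2=C3 furanone alkene with C3 on the ring oxygen, C4=C5 with methyl C15 on C4, C6 ester carbinol, C7, C8 lactone carbinol, C9, C10 bearing methyl C14 and the ring oxygen, C11 to C13 the methylene lactone) and are used for every ten-membered-ring compound.
Remark on SMILES: the cyclopentadienyl ligands on zirconium are written as σ-bonded rings.
Assumption: (S)-carvone, 4-methoxybenzyl alcohol, trichloroethylene, ethyl bromoacetate and methyl (R)-3-hydroxybutanoate are taken as commercial starting materials.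

Step 1
Reactants: 1 (S)-carvone
Product: 2 (1S,5S)-cis-carveol
Conditions: NaBH4, CeCl3·7H2O, MeOH, 0 °C
Reagents that add atoms: none
Why: Luche 1,2-reduction of the enone; axial hydride delivery to the half-chair that keeps the isopropenyl group equatorial should give the cis alcohol, which sets the carbinol centre.

Step 2
Reactants: 2 (1S,5S)-cis-carveol
Product: 3 (1S,5S)-cis-carveol tert-butyldimethylsilyl ether
Conditions: TBSCl, imidazole, DMF, 25 °C
Reagents that add atoms: tert-butyldimethylsilyl chloride, CC(C)(C)[Si](C)(C)Cl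
Why: Standard silyl ether formation on an unhindered secondary allylic alcohol; no stereocentre is touched.

Step 3
Reactants: 3 (1S,5S)-cis-carveol tert-butyldimethylsilyl ether
Product: 4 (4S,6S)-4-(tert-butyldimethylsilyloxy)-3-methyl-6-(prop-1-en-2-yl)cyclohex-2-en-1-one
Conditions: CrO3, 3,5-dimethylpyrazole, CH2Cl2, −20 °C
Reagents that add atoms: chromium trioxide, O=[Cr](=O)=O
Why: Allylic C–H oxidation with the CrO3–3,5-dimethylpyrazole complex; the ring methylene is the only free secondary allylic site of the trisubstituted alkene (the other carries the silyl ether) and the 1,1-disubstituted isopropenyl group is less prone to attack, so the 4-silyloxy enone should form with both stereocentres intact.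

Step 4
Reactants: 5 4-methoxybenzyl alcohol; 6 trichloroethylene
Product: 10 4-methoxybenzyl ethynyl ether, via potassium 4-methoxybenzyl oxide 7 (not isolated), via dichlorovinyl ether 8 (not isolated), via lithium alkoxyacetylide 9 (not isolated)
Conditions: KH, THF, 0 °C; Cl2C=CHCl, −50 → 25 °C; n-BuLi (2.2 equiv), −78 → −40 °C; MeOH, −78 °C
Reagents that add atoms: none
Why: One-pot alkynyl ether synthesis from an alcohol and trichloroethylene; the alkoxide adds to dichloroacetylene formed in the flask, n-BuLi then effects dehydrochlorination and chlorine–lithium exchange, and the acetylide is protonated cold so that the heat-sensitive benzylic alkynyl ether is never warmed.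

Step 5
Reactants: 10 4-methoxybenzyl ethynyl ether
Product: 12 (E)-1-iodo-2-(4-methoxybenzyloxy)ethene, via alkenyl-Zr(C5H5)2Cl 11 (not isolated)
Conditions: (C5H5)2Zr(H)Cl, THF, 0 → 25 °C; I2, −78 → 0 °C
Reagents that add atoms: iodine, II
Why: Hydrozirconation–iodination; syn addition of Zr–H puts zirconium on the terminal carbon of the alkoxyalkyne and iodinolysis of the C–Zr bond goes with retention, so the E iodide should result.

Step 6
Reactants: 4 (4S,6S)-4-(tert-butyldimethylsilyloxy)-3-methyl-6-(prop-1-en-2-yl)cyclohex-2-en-1-one; 12 (E)-1-iodo-2-(4-methoxybenzyloxy)ethene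
Product: 14 (1S,4S,6S)-4-(tert-butyldimethylsilyloxy)-1-[(E)-2-(4-methoxybenzyloxy)vinyl]-3-methyl-6-(prop-1-en-2-yl)cyclohex-2-en-1-ol, via alkenyllithium 13 (not isolated)
Conditions: 12, t-BuLi (2 equiv), Et2O, −78 °C; then 4, THF, −78 °C; aq NH4Cl
Reagents that add atoms: none
Why: Iodine–lithium exchange with retention of alkene geometry, then 1,2-addition of the alkenyllithium to the enone at low temperature to limit enolisation; approach anti to the neighbouring isopropenyl group, as in additions of alkenyl metals to 6-substituted cyclohexenones, should set the tertiary carbinol with the two alkenyl groups trans.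

Step 7
Reactants: 14 (1S,4S,6S)-4-(tert-butyldimethylsilyloxy)-1-[(E)-2-(4-methoxybenzyloxy)vinyl]-3-methyl-6-(prop-1-en-2-yl)cyclohex-2-en-1-ol
Product: 17 (3S,8S)-3-(tert-butyldimethylsilyloxy)-8-(4-methoxybenzyloxy)-4,10-dimethylcyclodeca-1(10)E,4Z-dien-6-one, via potassium alkoxide 15 (not isolated), via potassium enolate 16 (not isolated)
Conditions: KH, 18-crown-6, THF, 0 °C; AcOH, −78 °C
Reagents that add atoms: none
Why: Anionic oxy-Cope rearrangement: KH with 18-crown-6 gives the free alkoxide 15, whose [3,3] shift through a chair transition state with both alkenyl groups equatorial breaks C1–C6 and forms C8–C9 to give the cross-conjugated enolate 16, which is protonated at C7 on the cold quench. The closest known reaction type is the alkoxide-accelerated ring expansion of trans-1,2-divinylcyclohexanols to cyclodec-5-enones. The ten-membered ring arises by sigmatropic ring expansion of the six-membered ring (a four-atom insertion), not by end-to-end cyclisation, so no high dilution is needed. The new C8 stereocentre is controlled by the carvone-derived C1 centre, which fixes the sense of the chair, together with the E geometry of the enol ether, which keeps the 4-methoxybenzyloxy group equatorial and so gives 8S. The step needs chair over boat selectivity and E geometry at C1=C10; both follow from the trans diequatorial arrangement of the alkenyl groups, while the Z C4=C5 alkene is inherited from the cyclohexene. The equatorial C8–O bond lies in the nodal plane of the enolate, which together with the low temperature should hold back loss of the alkoxide.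

Step 8
Reactants: 17 (3S,8S)-3-(tert-butyldimethylsilyloxy)-8-(4-methoxybenzyloxy)-4,10-dimethylcyclodeca-1(10)E,4Z-dien-6-one; 18 ethyl bromoacetate
Product: 20 ethyl 2-[(3S,7R,8S)-3-(tert-butyldimethylsilyloxy)-8-(4-methoxybenzyloxy)-4,10-dimethyl-6-oxocyclodeca-1(10)E,4Z-dien-7-yl]acetate, via lithium enolate 19 (not isolated)
Conditions: LiN(SiMe3)2, THF, −78 °C; 18, DMPU, −78 → −40 °C
Reagents that add atoms: none
Why: Kinetic enolate alkylation; the base removes a C7 proton (the only sp3 α-position of the enone) to regenerate the E enolate, and the bromoacetate should attack its outer face, anti to the transannular C1=C10 unit, which sets C7 (R) with the acetate arm trans to the C8 oxygen, the centre remaining epimerisable next to the ketone if equilibration is needed.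

Step 9
Reactants: 20 ethyl 2-[(3S,7R,8S)-3-(tert-butyldimethylsilyloxy)-8-(4-methoxybenzyloxy)-4,10-dimethyl-6-oxocyclodeca-1(10)E,4Z-dien-7-yl]acetate
Product: 22 (3S,7R,8S)-3-(tert-butyldimethylsilyloxy)-6-oxo-4,10-dimethylcyclodeca-1(10)E,4Z-diene trans-fused 8,12-γ-lactone, via hydroxy ester 21 (not isolated)
Conditions: DDQ, CH2Cl2–pH 7 buffer, 0 °C; PPTS (cat.), CH2Cl2, 25 °C
Reagents that add atoms: none
Why: Oxidative cleavage of the 4-methoxybenzyl ether by DDQ leaves the silyl ether and alkenes alone, and the freed C8 hydroxyl closes the trans-fused γ-lactone by acid-catalysed transesterification while C6 is still a ketone, so that only the 8,12-lactone can form.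

Step 10
Reactants: 22 (3S,7R,8S)-3-(tert-butyldimethylsilyloxy)-6-oxo-4,10-dimethylcyclodeca-1(10)E,4Z-diene trans-fused 8,12-γ-lactone
Product: 23 (1R,10R)-1,10-diol of 22
Conditions: OsO4 (cat.), NMO, acetone–H2O, 0 → 25 °C
Reagents that add atoms: osmium tetroxide, O=[Os](=O)(=O)=O; N-methylmorpholine N-oxide, C[N+]1([O-])CCOCC1; water, O
Why: Catalytic syn-dihydroxylation; the electron-rich isolated trisubstituted alkene reacts in preference to the electron-poor enone alkene, and attack on the outer face of the E alkene in the ring conformer left by the rearrangement should place the C10 hydroxyl as required (10R), the C1 centre being destroyed later.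

Step 11
Reactants: 23 (1R,10R)-1,10-diol of 22
Product: 24 (1R,3S,10R)-1,3,10-triol
Conditions: HF·pyridine, pyridine, THF, 0 → 25 °C
Reagents that add atoms: none
Why: Fluoride cleavage of the secondary allylic silyl ether under buffered acidic conditions that spare the base-sensitive β-acyloxy ketone and the lactone.

Step 12
Reactants: 24 (1R,3S,10R)-1,3,10-triol
Product: 26 furanone keto lactone (C1 ketone, 3,10-oxygen bridge, C2=C3, C6 ketone, 8,12-lactone), via trione 25 (not isolated)
Conditions: IBX, DMSO, 25 °C; CSA (cat.), CH2Cl2, 25 °C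
Reagents that add atoms: none
Why: IBX oxidation turns both secondary alcohols into ketones without cleaving the 1,2-diol, and the resulting α'-hydroxy-1,3-diketone undergoes the standard acid-catalysed cyclodehydration (C10 hydroxyl onto C3, loss of water toward C2) to the 3(2H)-furanone, C10 being quaternary and not epimerisable.

Step 13
Reactants: 26 furanone keto lactone (C1 ketone, 3,10-oxygen bridge, C2=C3, C6 ketone, 8,12-lactone)
Product: 27 (6R)-alcohol of 26
Conditions: NaBH4, CeCl3·7H2O, MeOH–CH2Cl2, −78 °C
Reagents that add atoms: none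
Why: Luche reduction; the conjugated C6 ketone is far more electrophilic than the vinylogous-ester carbonyl of the furanone or the lactone, and the small hydride should add anti-periplanar to the pseudo-axial C7–H bond, as in reductions of 2-substituted cycloalkanones, giving the pseudo-equatorial (6R) alcohol trans to C11.

Step 14
Reactants: 27 (6R)-alcohol of 26
Product: 28 C6 triethylsilyl ether of 27
Conditions: Et3SiOTf, 2,6-lutidine, CH2Cl2, −78 °C
Reagents that add atoms: triethylsilyl trifluoromethanesulfonate, CC[Si](CC)(CC)OS(=O)(=O)C(F)(F)F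
Why: Silylation of the hindered secondary alcohol under non-nucleophilic conditions, so that no C6 alkoxide can open the neighbouring lactone during the enolate step that follows.

Step 15
Reactants: 28 C6 triethylsilyl ether of 27
Product: 32 α-methylene lactone C6 triethylsilyl ether, via lactone lithium enolate 29 (not isolated), via Mannich base 30 (not isolated), via ammonium iodide 31 (not isolated)
Conditions: LiN(i-Pr)2, THF, −78 °C; CH2=NMe2+ I−, −78 → 0 °C; MeI, MeOH, 25 °C; aq NaHCO3, EtOAc
Reagents that add atoms: dimethylmethyleneiminium iodide, C=[N+](C)C.[I-]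
Why: α-Methylenation of a γ-lactone by the Mannich route (enolate aminomethylation, quaternisation, base-induced elimination); the lactone methylene is the only acidic C–H site left, since the furanone has no enolisable α-hydrogen and C6 is protected.

Step 16
Reactants: 32 α-methylene lactone C6 triethylsilyl ether
Product: 33 α-methylene lactone (6R)-alcohol
Conditions: HF·pyridine, THF, 0 °C
Reagents that add atoms: none
Why: Fluoride cleavage of the triethylsilyl ether under mildly acidic conditions tolerated by the methylene lactone and the furanone.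

Step 17
Reactants: 34 methyl (R)-3-hydroxybutanoate
Product: 35 methyl (R)-3-(tert-butyldimethylsilyloxy)butanoate
Conditions: TBSCl, imidazole, DMF, 25 °C
Reagents that add atoms: tert-butyldimethylsilyl chloride, CC(C)(C)[Si](C)(C)Cl
Why: Standard silylation of the chiral-pool secondary alcohol, which keeps its configuration.

Step 18
Reactants: 35 methyl (R)-3-(tert-butyldimethylsilyloxy)butanoate
Product: 39 methyl (R)-3-(tert-butyldimethylsilyloxy)-2-methylidenebutanoate, via ester lithium enolate 36 (not isolated), via Mannich base 37 (not isolated), via ammonium iodide 38 (not isolated)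
Conditions: LiN(i-Pr)2, THF, −78 °C; CH2=NMe2+ I−, −78 → 0 °C; MeI, MeOH, 25 °C; DBU, CH2Cl2, 25 °C
Reagents that add atoms: dimethylmethyleneiminium iodide, C=[N+](C)C.[I-]
Why: Mannich-type α-methylenation of an ester enolate, generated and trapped at −78 °C where β-silyloxy ester enolates do not eliminate; the oxygen-bearing stereocentre carries no acidic hydrogen and is preserved.

Step 19
Reactants: 39 methyl (R)-3-(tert-butyldimethylsilyloxy)-2-methylidenebutanoate
Product: 40 (R)-3-(tert-butyldimethylsilyloxy)-2-methylidenebutanoic acid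
Conditions: LiOH, THF–H2O, 0 → 25 °C; 1 M HCl to pH 3
Reagents that add atoms: lithium hydroxide, [Li+].[OH-]
Why: Saponification of the methyl ester; the secondary silyl ether survives aqueous LiOH and the α-branched acrylate resists conjugate addition of hydroxide.

Step 20
Reactants: 33 α-methylene lactone (6R)-alcohol; 40 (R)-3-(tert-butyldimethylsilyloxy)-2-methylidenebutanoic acid
Product: 42 silyl-protected target ester, via mixed anhydride 41 (not isolated)
Conditions: 40, 2,4,6-Cl3C6H2COCl, Et3N, PhMe, 25 °C; then 33, DMAP, PhMe, 25 °C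
Reagents that add atoms: none
Why: Yamaguchi esterification through the mixed anhydride and DMAP acyl transfer, suited to a hindered secondary alcohol and an acrylic acid; the C6–O bond is not broken, so the configuration is retained, and the protected side-chain hydroxyl cannot self-acylate.

Step 21
Reactants: 42 silyl-protected target ester
Product: 43 target CNP0266753.1
Conditions: HF·pyridine, THF, 0 → 25 °C
Reagents that add atoms: none
Why: Fluoride cleavage of the secondary silyl ether under base-free conditions, which leaves the methylene lactone, the acrylate ester and the furanone untouched.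

Compound list
1 | (S)-carvone | CC1=CC[C@@H](CC1=O)C(C)=C | starting material
2 | (1S,5S)-cis-carveol (hydroxyl cis to isopropenyl) | CC1=CC[C@H](C(C)=C)C[C@@H]1O | intermediate
3 | (1S,5S)-cis-carveol tert-butyldimethylsilyl ether | CC1=CC[C@H](C(C)=C)C[C@@H]1O[Si](C)(C)C(C)(C)C | intermediate
4 | (4S,6S)-4-(tert-butyldimethylsilyloxy)-3-methyl-6-(prop-1-en-2-yl)cyclohex-2-en-1-one | CC1=CC(=O)[C@H](C(C)=C)C[C@@H]1O[Si](C)(C)C(C)(C)C | intermediate
5 | 4-methoxybenzyl alcohol | COc1ccc(CO)cc1 | starting material
6 | trichloroethylene | ClC=C(Cl)Cl | starting material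
7 | potassium 4-methoxybenzyl oxide | [K+].[O-]Cc1ccc(OC)cc1 | intermediate (not isolated)
8 | (E)-1,2-dichlorovinyl 4-methoxybenzyl ether | COc1ccc(CO/C(Cl)=C\Cl)cc1 | intermediate (not isolated)
9 | lithium (4-methoxybenzyloxy)acetylide | [Li]C#COCc1ccc(OC)cc1 | intermediate (not isolated)
10 | 4-methoxybenzyl ethynyl ether | C#COCc1ccc(OC)cc1 | intermediate
11 | chlorobis(cyclopentadienyl)[(E)-2-(4-methoxybenzyloxy)vinyl]zirconium | Cl[Zr](/C=C/OCc1ccc(OC)cc1)(C1C=CC=C1)C1C=CC=C1 | intermediate (not isolated)
12 | (E)-1-iodo-2-(4-methoxybenzyloxy)ethene | COc1ccc(CO/C=C/I)cc1 | intermediate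
13 | (E)-2-(4-methoxybenzyloxy)vinyllithium | [Li]/C=C/OCc1ccc(OC)cc1 | intermediate (not isolated)
14 | (1S,4S,6S)-4-(tert-butyldimethylsilyloxy)-1-[(E)-2-(4-methoxybenzyloxy)vinyl]-3-methyl-6-(prop-1-en-2-yl)cyclohex-2-en-1-ol (alkenyl groups trans; key-step precursor) | CC1=C[C@@](O)(/C=C/OCc2ccc(OC)cc2)[C@H](C(C)=C)C[C@@H]1O[Si](C)(C)C(C)(C)C | intermediate
15 | potassium alkoxide of 14 | [K+].CC1=C[C@@]([O-])(/C=C/OCc2ccc(OC)cc2)[C@H](C(C)=C)C[C@@H]1O[Si](C)(C)C(C)(C)C | intermediate (not isolated)
16 | potassium C6 enolate of 17 (C6=C7 E in the ring) | [K+].[O-]/C1=C\[C@@H](OCc2ccc(OC)cc2)C/C(C)=C/C[C@H](O[Si](C)(C)C(C)(C)C)/C(C)=C\1 | intermediate (not isolated)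
17 | (3S,8S)-3-(tert-butyldimethylsilyloxy)-8-(4-methoxybenzyloxy)-4,10-dimethylcyclodeca-1(10)E,4Z-dien-6-one (key-step product) | O=C1C[C@@H](OCc2ccc(OC)cc2)C/C(C)=C/C[C@H](O[Si](C)(C)C(C)(C)C)/C(C)=C\1 | intermediate
18 | ethyl bromoacetate | BrCC(=O)OCC | starting material
19 | lithium C6 enolate of 17 (C6=C7 E in the ring) | [Li+].[O-]/C1=C\[C@@H](OCc2ccc(OC)cc2)C/C(C)=C/C[C@H](O[Si](C)(C)C(C)(C)C)/C(C)=C\1 | intermediate (not isolated)
20 | ethyl 2-[(3S,7R,8S)-3-(tert-butyldimethylsilyloxy)-8-(4-methoxybenzyloxy)-4,10-dimethyl-6-oxocyclodeca-1(10)E,4Z-dien-7-yl]acetate | O=C1[C@H](CC(=O)OCC)[C@@H](OCc2ccc(OC)cc2)C/C(C)=C/C[C@H](O[Si](C)(C)C(C)(C)C)/C(C)=C\1 | intermediate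
21 | C8 hydroxy ester (20 without the 4-methoxybenzyl group) | O=C1[C@H](CC(=O)OCC)[C@@H](O)C/C(C)=C/C[C@H](O[Si](C)(C)C(C)(C)C)/C(C)=C\1 | intermediate (not isolated)
22 | (3S,7R,8S)-keto lactone: C6 ketone, trans-fused γ-lactone from C8–O to C12, C3 silyl ether, 1(10)E and 4Z alkenes | O=C1[C@@H]2CC(=O)O[C@H]2C/C(C)=C/C[C@H](O[Si](C)(C)C(C)(C)C)/C(C)=C\1 | intermediate
23 | (1R,10R)-1,10-diol of 22 | O=C1[C@@H]2CC(=O)O[C@H]2C[C@@](C)(O)[C@H](O)C[C@H](O[Si](C)(C)C(C)(C)C)/C(C)=C\1 | intermediate
24 | (1R,3S,10R)-1,3,10-triol (23 without the silyl group) | O=C1[C@@H]2CC(=O)O[C@H]2C[C@@](C)(O)[C@H](O)C[C@H](O)/C(C)=C\1 | intermediate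
25 | 1,3,6-trione with free C10 hydroxyl | O=C1[C@@H]2CC(=O)O[C@H]2C[C@@](C)(O)C(=O)CC(=O)/C(C)=C\1 | intermediate (not isolated)
26 | furanone keto lactone: 3(2H)-furanone (C1 ketone, C2=C3, oxygen bridge C3–O–C10), C6 ketone, 4Z alkene, 8,12-lactone | O=C1[C@@H]2CC(=O)O[C@H]2C[C@@]3(C)OC(=CC3=O)/C(C)=C\1 | intermediate
27 | (6R)-alcohol of 26 | C1C(=O)O[C@H]2C[C@@]3(C)OC(=CC3=O)/C(C)=C\[C@@H](O)[C@H]12 | intermediate
28 | C6 triethylsilyl ether of 27 | C1C(=O)O[C@H]2C[C@@]3(C)OC(=CC3=O)/C(C)=C\[C@@H](O[Si](CC)(CC)CC)[C@H]12 | intermediate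
29 | lithium enolate of lactone 28 (C11=C12) | [Li+].C1=C([O-])O[C@H]2C[C@@]3(C)OC(=CC3=O)/C(C)=C\[C@@H](O[Si](CC)(CC)CC)[C@H]12 | intermediate (not isolated)
30 | C11 dimethylaminomethyl lactone (C11 configuration not defined) | CN(C)CC1C(=O)O[C@H]2C[C@@]3(C)OC(=CC3=O)/C(C)=C\[C@@H](O[Si](CC)(CC)CC)[C@H]12 | intermediate (not isolated)
31 | C11 trimethylammoniomethyl lactone iodide | [I-].C[N+](C)(C)CC1C(=O)O[C@H]2C[C@@]3(C)OC(=CC3=O)/C(C)=C\[C@@H](O[Si](CC)(CC)CC)[C@H]12 | intermediate (not isolated)
32 | α-methylene lactone C6 triethylsilyl ether | C=C1C(=O)O[C@H]2C[C@@]3(C)OC(=CC3=O)/C(C)=C\[C@@H](O[Si](CC)(CC)CC)[C@H]12 | intermediate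
33 | α-methylene lactone (6R)-alcohol | C=C1C(=O)O[C@H]2C[C@@]3(C)OC(=CC3=O)/C(C)=C\[C@@H](O)[C@H]12 | intermediate
34 | methyl (R)-3-hydroxybutanoate | C[C@@H](O)CC(=O)OC | starting material
35 | methyl (R)-3-(tert-butyldimethylsilyloxy)butanoate | C[C@@H](O[Si](C)(C)C(C)(C)C)CC(=O)OC | intermediate
36 | lithium enolate of ester 35 | [Li+].C[C@@H](O[Si](C)(C)C(C)(C)C)C=C([O-])OC | intermediate (not isolated)
37 | methyl (3R)-3-(tert-butyldimethylsilyloxy)-2-(dimethylaminomethyl)butanoate (C2 not defined) | C[C@@H](O[Si](C)(C)C(C)(C)C)C(CN(C)C)C(=O)OC | intermediate (not isolated)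
38 | trimethylammonium iodide of 37 | [I-].C[C@@H](O[Si](C)(C)C(C)(C)C)C(C[N+](C)(C)C)C(=O)OC | intermediate (not isolated)
39 | methyl (R)-3-(tert-butyldimethylsilyloxy)-2-methylidenebutanoate | C[C@@H](O[Si](C)(C)C(C)(C)C)C(=C)C(=O)OC | intermediate
40 | (R)-3-(tert-butyldimethylsilyloxy)-2-methylidenebutanoic acid | C[C@@H](O[Si](C)(C)C(C)(C)C)C(=C)C(=O)O | intermediate
41 | mixed anhydride of 40 with 2,4,6-trichlorobenzoic acid | C[C@@H](O[Si](C)(C)C(C)(C)C)C(=C)C(=O)OC(=O)c1c(Cl)cc(Cl)cc1Cl | intermediate (not isolated)
42 | target with the side-chain hydroxyl as tert-butyldimethylsilyl ether | C=C1C(=O)O[C@H]2C[C@@]3(C)OC(=CC3=O)/C(C)=C\[C@@H](OC(=O)C(=C)[C@@H](C)O[Si](C)(C)C(C)(C)C)[C@H]12 | intermediate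
43 | CNP0266753.1: (6R,7R,8S,10R)-furanone 8,12-lactone with the C6 (R)-3-hydroxy-2-methylidenebutanoate | C=C1C(=O)O[C@H]2C[C@@]3(C)OC(=CC3=O)/C(C)=C\[C@@H](OC(=O)C(=C)[C@@H](C)O)[C@H]12 | target

Total step count: 21 steps. Longest linear sequence: 16 steps (steps 1, 2, 3, 6 to 16, 20, 21), from (S)-carvone.

Steps most likely to fail

Step 7. The potassium enolate carries the C8 alkoxy group in the β-position, so loss of 4-methoxybenzyl oxide by E1cB elimination, or migration of the C3 silyl group to the tertiary alkoxide before the shift, may compete with the rearrangement. The fallback removes the anion altogether and uses the neutral, thermal siloxy-Cope rearrangement. It sets out from 14, which is silylated at the tertiary hydroxyl (Me3SiOTf, 2,6-lutidine) to the trimethylsilyl ether of 14 F1. Heating in o-dichlorobenzene at about 180 °C should take this through the same chair to the trimethylsilyl enol ether of 17 F2. Mild hydrolysis (aqueous citric acid, THF) then returns the route at 17.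

Step 10. Osmylation may occur with poor or inverted facial selectivity if the ring prefers another conformer, which would set C10 wrongly. The fallback keeps the same facial preference but inverts its stereochemical consequence by epoxide opening. It sets out from 22, which is epoxidised with mCPBA (NaHCO3 buffer) on the outer face to the 1,10-epoxide F3. Acid-catalysed hydrolysis (dilute HClO4, aqueous THF, 0 °C) opens the epoxide at the tertiary C10 with inversion and gives the (1S,10R)-diol F4, in which C10 is as in 23 and only the expendable C1 centre differs. HF·pyridine then gives the (1S,10R)-triol F5, and IBX followed by acid returns the route at 26.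

Step 13. Hydride may be delivered to the other face of the C6 carbonyl, giving the C6 epimer. The fallback corrects the centre by substitution instead of by facial selection. It sets out from 26, whose reduction in that case gives the (6S)-alcohol F6. A Mitsunobu reaction with chloroacetic acid (PPh3, diisopropyl azodicarboxylate, PhMe) inverts C6 and gives the (6R)-chloroacetate F7. Thiourea with NaHCO3 in EtOH removes the chloroacetyl group without touching the lactone and returns the route at 27.

Further compounds
F1 | step 7 | trimethylsilyl ether of 14 | CC1=C[C@@](O[Si](C)(C)C)(/C=C/OCc2ccc(OC)cc2)[C@H](C(C)=C)C[C@@H]1O[Si](C)(C)C(C)(C)C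
F2 | step 7 | trimethylsilyl enol ether of 17 (C6=C7 E in the ring) | C[Si](C)(C)O/C1=C\[C@@H](OCc2ccc(OC)cc2)C/C(C)=C/C[C@H](O[Si](C)(C)C(C)(C)C)/C(C)=C\1
F3 | step 10 | 1,10-epoxide of 22 (oxygen on the face opposite to the hydroxyls of 23) | O=C1[C@@H]2CC(=O)O[C@H]2C[C@]3(C)O[C@H]3C[C@H](O[Si](C)(C)C(C)(C)C)/C(C)=C\1
F4 | step 10 | (1S,10R)-1,10-diol, C1 epimer of 23 | O=C1[C@@H]2CC(=O)O[C@H]2C[C@@](C)(O)[C@@H](O)C[C@H](O[Si](C)(C)C(C)(C)C)/C(C)=C\1
F5 | step 10 | (1S,3S,10R)-1,3,10-triol, C1 epimer of 24 | O=C1[C@@H]2CC(=O)O[C@H]2C[C@@](C)(O)[C@@H](O)C[C@H](O)/C(C)=C\1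
F6 | step 13 | (6S)-alcohol, C6 epimer of 27 | C1C(=O)O[C@H]2C[C@@]3(C)OC(=CC3=O)/C(C)=C\[C@H](O)[C@H]12
F7 | step 13 | (6R)-chloroacetate of 27 | C1C(=O)O[C@H]2C[C@@]3(C)OC(=CC3=O)/C(C)=C\[C@@H](OC(=O)CCl)[C@H]12
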